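The earlier runs and the new flask were generated by integration for an exercise.

- Left-handed product stands at 36.4% at 4.00 min in the spring flask. What I want is the right-handed substrate left behind, so I must decide whether to leave the spring flask as charged until 20 min or add free catalyst.

the same everywhere: left-handed substrate 0.40 M; right-handed substrate 0.40 M; gas 26 mM (held)
- spring: free catalyst 10 mol%; the very flask that is asked about, followed so far
- dawn: free catalyst 5 mol%; run made earlier
- flask: free catalyst 10 mol%; time 20 min

- spring (time / min: right-handed substrate / %, left-handed substrate / %, left-handed product / %): 0.667: 46.5, 40.1, 7.1; 1.33: 45.9, 33.7, 14.5; 2.00: 44.4, 27.0, 21.8; 2.50: 42.7, 23.3, 26.1; 3.00: 41.2, 20.0, 29.8; 4.00: 38.5, 13.0, 36.4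
- dawn (time / min: right-handed substrate / %, left-handed substrate / %, left-handed product / %): 1.00: 47.8, 41.8, 8.5; 2.00: 46.2, 33.9, 16.6; 3.00: 44.6, 27.4, 22.4; 5.00: 41.3, 17.3, 33.2; 8.00: 37.4, 9.0, 40.9; 15.0: 29.8, 3.4, 46.1

(standard deviation of a reading: 0.5 percentage points)

- whether the excess of right-handed substrate over left-handed substrate among what is left of the two reaches 90% by 20 min (no / yes)
- the highest excess of right-handed substrate over left-handed substrate among what is left of the two up to 20 min

- free catalyst is single-handed; left-handed substrate and right-handed substrate are mirror images of each other, charged as a racemate, each of them at the stated concentration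
- at the start none of the gas is in solution

- Right-handed substrate is consumed as well, so I need to know how the two losses are tied. The last spring readings give 5.15 for the selectivity factor, the logarithm of the fraction of left-handed substrate left over the logarithm of the fraction of right-handed substrate left.
- The last dawn readings give 5.19 at half the loading, so the two loadings read alike on this factor, and I add no free catalyst.
- Late on, [left-handed substrate] is a small correction to [right-handed substrate], so I reckon only their ratio. The wanted excess needs a ratio of 0.0526, and the factor turns that into [right-handed substrate] at 24.6% of the two substrates charged together.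
- The last spring reading gives right-handed substrate a rate constant of 0.0653 min⁻¹, and held steady that puts the spring flask there at 10.8 min, about half the time allowed.
- The constant may sag: the dawn flask gives 0.0382 min⁻¹ early and 0.0325 min⁻¹ late. Held steady, the constant reckons the spring flask at 99.1% by 20 min, so I commit to a top between 90% and that, and leave the flask alone.
- The forecast says yes with a top of 96%, “still rising at the end”.
- The spring flask gives yes and a top of 94.7%, passing 90% at 11.3 min with right-handed substrate at 26.2% of the two substrates charged together.

    reagent + catalyst intermediate A → free catalyst + left-handed product (k = 9.30 M⁻¹ s⁻¹)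
    reagent + catalyst intermediate B → free catalyst + right-handed product (k = 2.10 M⁻¹ s⁻¹)
    free catalyst + right-handed substrate ⇌ catalyst intermediate B (K = 7.50 M⁻¹, k = 2.10 M⁻¹ s⁻¹)
    gas ⇌ reagent, rate k4*(csat - [reagent]) (kL = 0.110 s⁻¹)
    2 free catalyst → spent catalyst A (k = 0.740 M⁻¹ s⁻¹)
    free catalyst + left-handed substrate ⇌ catalyst intermediate A (K = 13.0 M⁻¹, k = 3.90 M⁻¹ s⁻¹)
    free catalyst → spent catalyst B (k = 0.00560 s⁻¹)

- At 20.0 min in the spring flask, the step of free catalyst with left-handed substrate is slower than its step with right-handed substrate, at 0.050 of that rate, forward rates alone. [Left-handed substrate] then stands at 0.608% and [right-handed substrate] at 22.5%, which are 1.2% and 45% of what was charged of each and give a selectivity factor of 5.54 against the 5.15 I carried.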